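The numbers in the tables were computed for an exercise, noise included.

**Questions.** 4 questions stand on 3 flasks.

* the best flask by amount of target, in percent of the substrate charged; "all alike" if 1.5 percentage points covers them all (Tuesday's / Friday's / Wednesday's / all alike)
* amount of target at the end, in percent of the substrate charged, Tuesday's
* amount of target at the end, in percent of the substrate charged, Friday's
* amount of target at the end, in percent of the substrate charged, Wednesday's

| flask | substrate | reagent | temperature | remark | time |
|---|---|---|---|---|---|
| summer | 12 mM | 8 mM | 30 °C | run made earlier |  |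
| midnight | 12 mM | 18 mM | 60 °C | run made earlier |  |
| winter | 24 mM | 12 mM | 30 °C | run made earlier |  |
| Tuesday's | 12 mM | 12.0 mM | 35 °C |  | 5.0 min |
| Friday's | 12 mM | 12.0 mM | 60 °C |  | 5.0 min |
| Wednesday's | 12 mM | 12.0 mM | 85 °C |  | 5.0 min |

summer run (percent of the substrate charged)

| time / min | target / % |
|---|---|
| 0.417 | 0.4 |
| 1.33 | 2.4 |
| 2.00 | 2.4 |
| 3.00 | 3.8 |
| 5.00 | 6.4 |
| 6.00 | 7.7 |

midnight run (percent of the substrate charged)

| time / s | target / % |
|---|---|
| 20.0 | 4.4 |
| 40.0 | 8.0 |
| 50.0 | 9.1 |
| 80.0 | 13.0 |
| 120 | 17.1 |

winter run (percent of the substrate charged)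

| time / min | target / % |
|---|---|
| 0.500 | 1.0 |
| 0.833 | 3.2 |
| 1.50 | 4.6 |
| 3.00 | 8.7 |
| 6.00 | 16.9 |

(each reading ± 0.5 percentage points)

- steps under discussion: substrate + reagent -> target; target -> over-reaction product; target <-> isomer of the product

**Starting rates.** Summer and winter change both charges, so the order in reagent stays open; this reckoning takes it as one. Summer's last reading, scaled to 12.0 mM of reagent, gives a starting rate of 0.0192 min⁻¹ at 30 °C, as a fraction of the charge. Midnight's first reading, scaled likewise, gives 0.0880 min⁻¹ at 60 °C, with that reading's scatter of 0.5 percentage points. Spreading that ratio evenly over the degrees between the two runs gives 0.0248 min⁻¹ for Tuesday's and 0.312 min⁻¹ for Wednesday's.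

**Reagent balance.** Substrate and reagent are charged alike, so they fall together, and a rate of second order overall falls with the square of the share left. Friday's then reaches 30.6 %: this is the spent share, rate times time divided by one plus rate times time, and it is a reckoned ceiling for target.

**Time ladder.** Wednesday's fills fastest, with a filling time of 3.21 min, shorter than the 5.0 min allowed, and a spent share of 61.0 %. Friday's takes 11.4 min. Tuesday's takes 40.3 min and spends 11.0 %. In the winter run target grows from 8.7 % to 16.9 %, twice, over twice the time, so no loss shows in that run at 30 °C; this reading places no loss on the ladder for Friday's or Wednesday's. This reckoning commits to Tuesday's near 11.0 % and Friday's just below 30.6 %, and leaves Wednesday's unsized.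

**The forecast.** It names Tuesday's, with 14.5 %, 11.5 % and 3.5 %, reading the midnight curve thus: "so target is being lost at about 0.4/min at 60 °C". Its Tuesday's figure stands above the ceiling reckoned here, and its Friday's figure far below.

**The flasks.** Friday's gives most: Tuesday's 10.8 %, Friday's 28.3 %, Wednesday's 24.9 %.

    substrate + reagent → target, rate k1*[substrate]^2*[reagent]^0.5 (k = 1.26 L¹·⁵ mol⁻¹·⁵ s⁻¹, Ea = 47.0 kJ mol⁻¹)
    target → over-reaction product (k = 1.62 × 10⁻⁴ s⁻¹, Ea = 100 kJ mol⁻¹)
    target ⇌ isomer of the product (K = 0.982, k = 3.81 × 10⁻⁴ s⁻¹, Ea = 113 kJ mol⁻¹, ΔH = −5.00 kJ mol⁻¹)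
    (constants at 60 °C)

**Fill against drain.** Friday's has spent 31.0 % of its reagent against a spent share of 30.6 %, target's forward half-life through both exits at that temperature, 21.3 min, is longer than the 5.0 min of the run, and 28.3 % of target stands there. Wednesday's has spent 56.1 % against a spent share of 61.0 %, and beside its 24.9 % of target stand 12.9 % of over-reaction product and 18.4 % of isomer of the product.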